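**Strategy.** The synthesis rests on closing the α-methylene-γ-butyrolactone by O-alkylation at C6 instead of by acylation. C6 is an allylic carbinol carbon between the C4=C5 olefin and the ring-fusion centre C7. A syn-selective Barbier addition of a tartrate-derived (Z)-allylzinc (C7) to a (Z)-β-iodoenal (C6) gives the open-chain 6-epi γ-hydroxy acid. An intramolecular Mitsunobu reaction then forges the lactone O–C6 bond with inversion, giving the trans-fused lactone in one operation and leaving the tertiary C10 carbinol untouched. Nozaki–Hiyama–Kishi closure of the ten-membered ring (C3–C4), oxidation, gold-catalysed transannular 3(2H)-furanone formation and two esterifications complete the target.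

Key step: step 12

Remark: atoms are numbered as in germacranolides (C1–C15, C6 bearing the lactone oxygen); "6-epi" means the C6 epimer of the target series. The epimer mixtures at C7 in 9 and at C3 in 22 do not matter, because both centres become sp2.

Step 1
Reactants: 1 dimethyl (4R,5R)-2,2-dimethyl-1,3-dioxolane-4,5-dicarboxylate (dimethyl 2,3-O-isopropylidene-L-tartrate)
Product: 2 (4R,5R)-N4,N5-dimethoxy-N4,N5,2,2-tetramethyl-1,3-dioxolane-4,5-dicarboxamide (bis-Weinreb amide)
Conditions: MeNH(OMe)·HCl, iPrMgCl, THF, −20 → 0 °C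
Reagents that add atoms: N,O-dimethylhydroxylamine hydrochloride (CNOC.Cl)
Why: Aminolysis of both esters by the magnesium amide (Weinreb amide formation) should leave the trans-dioxolane centres (later C8 and C9) untouched.

Step 2
Reactants: 2 bis-Weinreb amide
Product: 3 (4R,5R)-5-acetyl-N-methoxy-N,2,2-trimethyl-1,3-dioxolane-4-carboxamide
Conditions: MeMgBr (1.1 equiv), THF, −78 → −20 °C; aq NH4Cl
Reagents that add atoms: methylmagnesium bromide (C[Mg]Br)
Why: Weinreb ketone synthesis; the stable magnesium chelate of the first adduct and the stoichiometry should limit the C2-symmetric diamide to mono-addition, giving the C10 methyl ketone.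

Step 3
Reactants: 3 keto amide; 4 3,3-diethoxyprop-1-yne
Product: 6 (4R,5R)-5-[(2R)-5,5-diethoxy-2-hydroxypent-3-yn-2-yl]-N-methoxy-N,2,2-trimethyl-1,3-dioxolane-4-carboxamide, via alkynylmagnesium bromide 5 (not isolated)
Conditions: 4, EtMgBr, THF, 0 °C → rt; then 3, MgBr2·OEt2, CH2Cl2/THF, −78 → −40 °C
Reagents that add atoms: none
Why: Cram-chelate-controlled 1,2-addition of an alkynyl Grignard reagent to the α-alkoxy methyl ketone (Mg bridging C10=O and O9, attack anti to C8) should set C10 with O9 and O10 syn, the ketone reacting ahead of the Weinreb amide.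

Step 4
Reactants: 6 tertiary propargylic alcohol
Product: 7 (4R,5R)-5-[(2R)-5,5-diethoxy-2-hydroxypent-3-yn-2-yl]-2,2-dimethyl-1,3-dioxolane-4-carbaldehyde
Conditions: DIBAL-H (2.5 equiv), THF, −78 °C; Rochelle salt
Reagents that add atoms: none
Why: Weinreb amide reduction stops at the aldehyde (C7) through the chelated aluminium hemiaminal, and −78 °C avoids hydroalumination of the propargylic alcohol.

Step 5
Reactants: 7 aldehyde; 8 methyl acrylate
Product: 9 methyl 2-{hydroxy[5-((2R)-5,5-diethoxy-2-hydroxypent-3-yn-2-yl)-2,2-dimethyl-1,3-dioxolan-4-yl]methyl}prop-2-enoate (dioxolane centres as in 7, both C7 epimers)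
Conditions: DABCO, 8 (excess, neat), cat. MeOH, rt
Reagents that add atoms: none
Why: Morita–Baylis–Hillman reaction attaches C11–C13 to C7; the new carbinol centre is formed as a mixture, which is irrelevant because C7 becomes sp2 in step 6.

Step 6
Reactants: 9 Morita–Baylis–Hillman adduct
Product: 10 methyl (Z)-2-(bromomethyl)-3-[5-((2R)-5,5-diethoxy-2-hydroxypent-3-yn-2-yl)-2,2-dimethyl-1,3-dioxolan-4-yl]prop-2-enoate (dioxolane centres as in 7)
Conditions: NBS, Me2S, CH2Cl2, −20 → 0 °C
Reagents that add atoms: N-bromosuccinimide (O=C1CCC(=O)N1Br)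
Why: Corey–Kim-type activation of the secondary allylic alcohol and SN2′ return of bromide (allylic transposition) should give the thermodynamically preferred Z-2-(bromomethyl)enoate, the hindered tertiary C10 hydroxyl staying intact.

Step 7
Reactants: 11 but-2-yne-1,4-diol
Product: 12 4-[(tert-butyldiphenylsilyl)oxy]but-2-yn-1-ol
Conditions: NaH (1 equiv), TBDPSCl (1 equiv), THF, 0 °C → rt, 11 in excess
Reagents that add atoms: tert-butyl(chloro)diphenylsilane (CC(C)(C)[Si](Cl)(c1ccccc1)c1ccccc1)
Why: Statistical monosilylation of a symmetrical diol through its monosodium alkoxide gives the future C15-O silyl ether.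

Step 8
Reactants: 12 monosilyl ether
Product: 14 (Z)-4-[(tert-butyldiphenylsilyl)oxy]-3-iodobut-2-en-1-ol, via cyclic alkenylalanate 13 (not isolated)
Conditions: Red-Al, THF, 0 °C → rt; then I2, −78 → 0 °C
Reagents that add atoms: iodine (II)
Why: Hydroxyl-directed trans-hydroalumination of the propargylic alcohol (hydride to C5, aluminium on C4 in a five-membered alkoxyalanate) and iododealumination with retention fix the olefin geometry, C6 cis to iodine.

Step 9
Reactants: 14 (Z)-iodo allylic alcohol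
Product: 15 (Z)-4-[(tert-butyldiphenylsilyl)oxy]-3-iodobut-2-enal
Conditions: MnO2, CH2Cl2, rt, dark
Reagents that add atoms: none
Why: Chemoselective MnO2 oxidation of the primary allylic alcohol should give the C6 enal without Z/E isomerisation.

Step 10
Reactants: 10 Z-allyl bromide; 15 (Z)-β-iodoenal
Product: 17 open-chain hydroxy ester (methyl ester at C12, C11=C13 methylene, C7 as in the target, C6-OH syn to C8 = 6-epi, Z-C5=C4(I)–C15H2OTBDPS, C8/C9 acetonide, C10 carbinol, C1≡C2–C3 diethyl acetal), via allylzinc bromide 16 (not isolated)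
Conditions: Zn dust, THF/sat. aq NH4Cl, 0 °C → rt
Reagents that add atoms: none
Why: Barbier allylation through a chair (Zimmerman–Traxler) transition state, in which the Z-γ-substituted allylzinc reacts at C7 and should give the syn adduct, while A(1,3) strain holds H8 in the olefin plane so that the enal adds anti to the bulky C9 branch of the dioxolane, setting C7 as in the target.

Step 11
Reactants: 17 hydroxy ester
Product: 18 6-epi γ-hydroxy acid (17 with CO2H in place of CO2Me)
Conditions: LiOH·H2O, THF/H2O, 0 °C; cold dilute HCl to pH 5, used at once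
Reagents that add atoms: lithium hydroxide ([Li+].[OH-])
Why: Saponification of the acrylate ester (BAc2) leaves all stereocentres untouched, and any cis-lactone formed in step 10 is opened to the same hydroxy acid.

Step 12
Reactants: 18 6-epi γ-hydroxy acid
Product: 20 trans-α-methylene-γ-butyrolactone (6S,7S, geometry as in the target; C6 bears the Z-iodoalkenyl chain, C7 the acetonide–carbinol–alkynyl acetal chain), via alkoxyphosphonium carboxylate 19 (not isolated)
Conditions: PPh3, DIAD, THF (5 mM), −20 → 0 °C, slow addition of 18 to the preformed betaine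
Reagents that add atoms: none
Why: The PPh3/DIAD betaine deprotonates the acid and converts the only activatable hydroxyl, the secondary allylic C6–OH, into alkoxyphosphonium 19, whose tethered carboxylate displaces Ph3P=O at C6 from the rear, so the ring O–C6 bond forms with inversion. The closest known reaction type is the Mitsunobu lactonisation of γ-hydroxy acids with inversion at the carbinol carbon. The butyrolactone ring (O–C6–C7–C11–C12) closes in the 5-exo-tet mode. C6 is the one stereocentre that changes: the stereospecific SN2 event acts on the syn (6-epi) carbinol from step 10, and with C7 fixed this places C5 and C8 trans on the lactone as in the target. The step needs O-alkyl closure (inversion) to win over acyl closure through an acyloxyphosphonium (retention) and over SN2′ attack at C4; the tertiary C10–OH cannot be activated, SN2′ closure would need a seven-membered ring at the iodine-bearing C4, and slow addition to excess betaine at low temperature and high dilution favours the alkoxyphosphonium path.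

Step 13
Reactants: 20 lactone acetal
Product: 21 lactone ynal (C3 aldehyde on the C1≡C2 alkyne)
Conditions: Amberlyst-15, acetone/H2O (50:1), rt
Reagents that add atoms: water (O)
Why: Acid-catalysed acetal hydrolysis, with acetone as solvent holding the isopropylidene ketal in place by mass action.

Step 14
Reactants: 21 lactone ynal
Product: 22 ten-membered carbocyclic enyne alcohol (C3 carbinol, both epimers; C4=C5 Z, trans-lactone, C8/C9 acetonide, C10-OH)
Conditions: CrCl2 (10 equiv), NiCl2 (cat.), degassed DMSO/THF, 3 mM, rt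
Reagents that add atoms: none
Why: Intramolecular Nozaki–Hiyama–Kishi reaction (oxidative addition of nickel to the vinyl iodide with retention of geometry, transmetalation to chromium(III), addition to the ynal) should close the ten-membered ring at C3–C4.

Step 15
Reactants: 22 macrocyclic alcohol
Product: 23 macrocyclic γ-hydroxy ynone (C3 ketone)
Conditions: MnO2, CH2Cl2, rt
Reagents that add atoms: none
Why: MnO2 oxidises only the doubly activated (allylic and propargylic) C3 carbinol, and both C3 epimers converge on one ketone.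

Step 16
Reactants: 23 macrocyclic γ-hydroxy ynone
Product: 24 3(2H)-furanone (3,10-epoxy bridge) with trans-lactone, C8/C9 acetonide and C15-OTBDPS
Conditions: (p-CF3C6H4)3PAuCl (5 mol%), AgOTf (5 mol%), wet toluene, rt
Reagents that add atoms: none
Why: Gold(I)-catalysed cycloisomerisation of a γ-hydroxy alkynone to a 3(2H)-furanone (oxygen delivered to C1 of the activated ynone, attack of the C10 hydroxyl on C3, loss of water) should proceed transannularly, with C10 keeping its configuration because its C–O bond is never broken.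

Step 17
Reactants: 24 acetonide
Product: 25 8,9-diol (C15-OTBDPS)
Conditions: AcOH/H2O (4:1), 45 °C
Reagents that add atoms: none
Why: Acid hydrolysis of the strained trans-fused isopropylidene ketal is tolerated by the primary TBDPS ether, the lactone and the furanone.

Step 18
Reactants: 25 8,9-diol
Product: 26 8-O-methacrylate, C9-OH free
Conditions: methacrylic anhydride (1.1 equiv), DMAP (cat.), Et3N, CH2Cl2, −40 → −20 °C
Reagents that add atoms: methacrylic anhydride (C=C(C)C(=O)OC(=O)C(C)=C)
Why: DMAP-catalysed acylation at low temperature should select the C8 hydroxyl over the neopentyl-type C9 hydroxyl next to quaternary C10.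

Step 19
Reactants: 26 8-O-methacrylate
Product: 27 8-O-methacrylate 9-O-angelate (C15-OTBDPS)
Conditions: angelic acid, 2,4,6-Cl3C6H2COCl, Et3N, toluene, rt; then 26, 80 °C, no DMAP
Reagents that add atoms: angelic acid (C/C=C(/C)C(=O)O)
Why: Yamaguchi esterification through the mixed 2,4,6-trichlorobenzoic anhydride without nucleophilic catalyst should acylate the hindered C9 hydroxyl without Z→E isomerisation of the angelate to the tiglate.

Step 20
Reactants: 27 silyl ether
Product: 28 target, (4Z,6R,7S,8S,9R,10S)-9-angeloyloxy-15-hydroxy-8-methacryloyloxy-1-oxo-3,10-epoxygermacra-2,4,11(13)-trien-12,6-olide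
Conditions: HF·pyridine, pyridine/THF, 0 °C → rt
Reagents that add atoms: none
Why: Buffered fluoride cleavage of the primary silyl ether should spare the three esters, the furanone and the α-methylene lactone.

**Compound list**

1 | dimethyl (4R,5R)-2,2-dimethyl-1,3-dioxolane-4,5-dicarboxylate | COC(=O)[C@@H]1OC(C)(C)O[C@H]1C(=O)OC | starting material
2 | (4R,5R)-N4,N5-dimethoxy-N4,N5,2,2-tetramethyl-1,3-dioxolane-4,5-dicarboxamide | CON(C)C(=O)[C@@H]1OC(C)(C)O[C@H]1C(=O)N(C)OC | intermediate
3 | (4R,5R)-5-acetyl-N-methoxy-N,2,2-trimethyl-1,3-dioxolane-4-carboxamide | CON(C)C(=O)[C@@H]1OC(C)(C)O[C@H]1C(C)=O | intermediate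
4 | 3,3-diethoxyprop-1-yne | C#CC(OCC)OCC | starting material
5 | (3,3-diethoxyprop-1-ynyl)magnesium bromide | CCOC(OCC)C#C[Mg]Br | intermediate (not isolated)
6 | (4R,5R)-5-[(2R)-5,5-diethoxy-2-hydroxypent-3-yn-2-yl]-N-methoxy-N,2,2-trimethyl-1,3-dioxolane-4-carboxamide | CON(C)C(=O)[C@@H]1OC(C)(C)O[C@H]1[C@](C)(O)C#CC(OCC)OCC | intermediate
7 | (4R,5R)-5-[(2R)-5,5-diethoxy-2-hydroxypent-3-yn-2-yl]-2,2-dimethyl-1,3-dioxolane-4-carbaldehyde | O=C[C@@H]1OC(C)(C)O[C@H]1[C@](C)(O)C#CC(OCC)OCC | intermediate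
8 | methyl acrylate | C=CC(=O)OC | starting material
9 | Morita–Baylis–Hillman adduct of 7 (C7 carbinol, both epimers; other centres as in 7) | COC(=O)C(=C)C(O)[C@@H]1OC(C)(C)O[C@H]1[C@](C)(O)C#CC(OCC)OCC | intermediate
10 | methyl (Z)-2-(bromomethyl)-3-(dioxolan-4-yl)prop-2-enoate derived from 9 (centres as in 7) | COC(=O)/C(CBr)=C/[C@@H]1OC(C)(C)O[C@H]1[C@](C)(O)C#CC(OCC)OCC | intermediate
11 | but-2-yne-1,4-diol | OCC#CCO | starting material
12 | 4-[(tert-butyldiphenylsilyl)oxy]but-2-yn-1-ol | OCC#CCO[Si](c1ccccc1)(c1ccccc1)C(C)(C)C | intermediate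
13 | sodium cyclic alkenylalanate (five-membered alkoxy-alanate from 12) | [Na+].COCCO[Al-]1(OCCOC)OCC=C1CO[Si](c2ccccc2)(c2ccccc2)C(C)(C)C | intermediate (not isolated)
14 | (Z)-4-[(tert-butyldiphenylsilyl)oxy]-3-iodobut-2-en-1-ol | OC/C=C(\I)CO[Si](c1ccccc1)(c1ccccc1)C(C)(C)C | intermediate
15 | (Z)-4-[(tert-butyldiphenylsilyl)oxy]-3-iodobut-2-enal | O=C/C=C(\I)CO[Si](c1ccccc1)(c1ccccc1)C(C)(C)C | intermediate
16 | allylzinc bromide from 10 | COC(=O)/C(C[Zn]Br)=C/[C@@H]1OC(C)(C)O[C@H]1[C@](C)(O)C#CC(OCC)OCC | intermediate (not isolated)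
17 | syn Barbier adduct, methyl ester (C7 as in target, 6-epi carbinol) | COC(=O)C(=C)[C@@H]([C@@H](O)/C=C(\I)CO[Si](c1ccccc1)(c1ccccc1)C(C)(C)C)[C@@H]1OC(C)(C)O[C@H]1[C@](C)(O)C#CC(OCC)OCC | intermediate
18 | 6-epi γ-hydroxy acid | OC(=O)C(=C)[C@@H]([C@@H](O)/C=C(\I)CO[Si](c1ccccc1)(c1ccccc1)C(C)(C)C)[C@@H]1OC(C)(C)O[C@H]1[C@](C)(O)C#CC(OCC)OCC | intermediate
19 | C6 alkoxytriphenylphosphonium carboxylate of 18 | [O-]C(=O)C(=C)[C@@H]([C@@H](O[P+](c1ccccc1)(c1ccccc1)c1ccccc1)/C=C(\I)CO[Si](c1ccccc1)(c1ccccc1)C(C)(C)C)[C@@H]1OC(C)(C)O[C@H]1[C@](C)(O)C#CC(OCC)OCC | intermediate (not isolated)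
20 | trans-α-methylene-γ-butyrolactone (6S,7S), vinyl iodide, diethyl acetal | C=C1C(=O)O[C@H](/C=C(\I)CO[Si](c2ccccc2)(c2ccccc2)C(C)(C)C)[C@H]1[C@@H]3OC(C)(C)O[C@H]3[C@](C)(O)C#CC(OCC)OCC | intermediate
21 | lactone ynal | C=C1C(=O)O[C@H](/C=C(\I)CO[Si](c2ccccc2)(c2ccccc2)C(C)(C)C)[C@H]1[C@@H]3OC(C)(C)O[C@H]3[C@](C)(O)C#CC=O | intermediate
22 | macrocyclic enyne alcohol (C3 carbinol, both epimers) | CC1(C)O[C@H]2[C@H]3C(=C)C(=O)O[C@@H]3/C=C(/CO[Si](c4ccccc4)(c4ccccc4)C(C)(C)C)C(O)C#C[C@@](C)(O)[C@@H]2O1 | intermediate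
23 | macrocyclic γ-hydroxy ynone | CC1(C)O[C@H]2[C@H]3C(=C)C(=O)O[C@@H]3/C=C(/CO[Si](c4ccccc4)(c4ccccc4)C(C)(C)C)C(=O)C#C[C@@](C)(O)[C@@H]2O1 | intermediate
24 | furanone lactone with 8,9-acetonide and 15-OTBDPS | CC1(C)O[C@H]2[C@H]3C(=C)C(=O)O[C@@H]3/C=C(/CO[Si](c4ccccc4)(c4ccccc4)C(C)(C)C)C4=CC(=O)[C@@](C)(O4)[C@@H]2O1 | intermediate
25 | 8,9-diol, 15-OTBDPS | O[C@H]1[C@H]2C(=C)C(=O)O[C@@H]2/C=C(/CO[Si](c3ccccc3)(c3ccccc3)C(C)(C)C)C2=CC(=O)[C@@](C)(O2)[C@@H]1O | intermediate
26 | 8-O-methacrylate, 9-OH, 15-OTBDPS | C=C(C)C(=O)O[C@H]1[C@H]2C(=C)C(=O)O[C@@H]2/C=C(/CO[Si](c3ccccc3)(c3ccccc3)C(C)(C)C)C2=CC(=O)[C@@](C)(O2)[C@@H]1O | intermediate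
27 | 8-O-methacrylate 9-O-angelate, 15-OTBDPS | C=C(C)C(=O)O[C@H]1[C@H]2C(=C)C(=O)O[C@@H]2/C=C(/CO[Si](c3ccccc3)(c3ccccc3)C(C)(C)C)C2=CC(=O)[C@@](C)(O2)[C@@H]1OC(=O)/C(C)=C\C | intermediate
28 | (4Z,6R,7S,8S,9R,10S)-9-angeloyloxy-15-hydroxy-8-methacryloyloxy-1-oxo-3,10-epoxygermacra-2,4,11(13)-trien-12,6-olide | C=C(C)C(=O)O[C@H]1[C@H]2C(=C)C(=O)O[C@@H]2/C=C(/CO)C2=CC(=O)[C@@](C)(O2)[C@@H]1OC(=O)/C(C)=C\C | target

**Step count and risks**

Total step count: 20. Longest linear sequence: 17 steps (steps 1–6, then 10–20); steps 7–9 form the side branch.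

Steps most likely to fail:

1. Step 14 (Nozaki–Hiyama–Kishi ring closure). Oligomerisation may compete with closure of the strained ten-membered enyne ring, and the alkenylchromium may expel the C6 lactone carboxylate (allene formation). The fallback makes the C3–C4 bond intermolecularly and closes the ring at C6–C7 instead, with the lactone closed last by the same Mitsunobu inversion. It sets out from 9 and 14. Acetal hydrolysis of 9 (Amberlyst-15, acetone/H2O) gives the ynal F1. Intermolecular Nozaki–Hiyama–Kishi coupling of F1 with 14 gives the open-chain C3 carbinol F2. MnO2 oxidises the C3 and C6 carbinols, but not the acrylate-deactivated C7 carbinol, to the ynone enal F3. Gold(I) catalysis as in step 16 gives the open-chain furanone enal F4, and NBS/Me2S as in step 6 gives the Z-allyl bromide F5. Zinc-mediated Barbier cyclisation at high dilution should give the macrocyclic 6-epi hydroxy ester F6, and LiOH gives the macrocyclic hydroxy acid F7. Mitsunobu lactonisation as in step 12 comes back to the route at 24.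

2. Step 10 (Barbier addition). The syn/anti ratio at C6 may erode through an equilibrating allylzinc or an open transition state. The fallback sets C6 by reduction instead of by the C–C bond formation. It sets out from the C6-epimeric mixture 17: Dess–Martin oxidation gives the C6 ketone F8, and oxazaborolidine-catalysed borane (CBS) reduction, with the catalyst enantiomer chosen to give the 6-epi alcohol, comes back at 17.

3. Step 18 (site-selective methacryloylation). Discrimination between the C8 and C9 hydroxyls may be insufficient, or the acyl group may migrate. The fallback is a silyl relay from 25. TESOTf/2,6-lutidine at −78 °C should silylate the more accessible C8 hydroxyl to give the 8-O-triethylsilyl ether F9. Angeloylation of C9 as in step 19 gives the 8-O-triethylsilyl 9-O-angelate F10. PPTS/MeOH removes only the triethylsilyl group, giving the 9-O-angelate C8 alcohol F11. Methacrylic anhydride/DMAP then comes back at 27.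

Further compounds
F1 | step 14 | ynal from 9 (acetal hydrolysed) | COC(=O)C(=C)C(O)[C@@H]1OC(C)(C)O[C@H]1[C@](C)(O)C#CC=O
F2 | step 14 | open-chain C3 carbinol from F1 and 14 | COC(=O)C(=C)C(O)[C@@H]1OC(C)(C)O[C@H]1[C@](C)(O)C#CC(O)/C(CO[Si](c1ccccc1)(c1ccccc1)C(C)(C)C)=C\CO
F3 | step 14 | ynone enal | COC(=O)C(=C)C(O)[C@@H]1OC(C)(C)O[C@H]1[C@](C)(O)C#CC(=O)/C(CO[Si](c1ccccc1)(c1ccccc1)C(C)(C)C)=C\C=O
F4 | step 14 | open-chain furanone enal | COC(=O)C(=C)C(O)[C@@H]1OC(C)(C)O[C@H]1[C@]2(C)OC(=CC2=O)/C(CO[Si](c1ccccc1)(c1ccccc1)C(C)(C)C)=C\C=O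
F5 | step 14 | open-chain furanone enal Z-allyl bromide | COC(=O)/C(CBr)=C/[C@@H]1OC(C)(C)O[C@H]1[C@]2(C)OC(=CC2=O)/C(CO[Si](c1ccccc1)(c1ccccc1)C(C)(C)C)=C\C=O
F6 | step 14 | macrocyclic 6-epi hydroxy ester | CC1(C)O[C@H]2[C@@H](C(=C)C(=O)OC)[C@@H](O)/C=C(/CO[Si](c3ccccc3)(c3ccccc3)C(C)(C)C)C3=CC(=O)[C@@](C)(O3)[C@@H]2O1
F7 | step 14 | macrocyclic 6-epi hydroxy acid | CC1(C)O[C@H]2[C@@H](C(=C)C(=O)O)[C@@H](O)/C=C(/CO[Si](c3ccccc3)(c3ccccc3)C(C)(C)C)C3=CC(=O)[C@@](C)(O3)[C@@H]2O1
F8 | step 10 | C6 ketone of 17 | COC(=O)C(=C)[C@@H](C(=O)/C=C(\I)CO[Si](c1ccccc1)(c1ccccc1)C(C)(C)C)[C@@H]1OC(C)(C)O[C@H]1[C@](C)(O)C#CC(OCC)OCC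
F9 | step 18 | 8-O-triethylsilyl ether of 25 | CC[Si](CC)(CC)O[C@H]1[C@H]2C(=C)C(=O)O[C@@H]2/C=C(/CO[Si](c3ccccc3)(c3ccccc3)C(C)(C)C)C2=CC(=O)[C@@](C)(O2)[C@@H]1O
F10 | step 18 | 8-O-triethylsilyl 9-O-angelate | CC[Si](CC)(CC)O[C@H]1[C@H]2C(=C)C(=O)O[C@@H]2/C=C(/CO[Si](c3ccccc3)(c3ccccc3)C(C)(C)C)C2=CC(=O)[C@@](C)(O2)[C@@H]1OC(=O)/C(C)=C\C
F11 | step 18 | 9-O-angelate C8 alcohol | O[C@H]1[C@H]2C(=C)C(=O)O[C@@H]2/C=C(/CO[Si](c3ccccc3)(c3ccccc3)C(C)(C)C)C2=CC(=O)[C@@](C)(O2)[C@@H]1OC(=O)/C(C)=C\C
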